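## Retrosynthetic overview

1. Locants follow the C19 chain: the oxolane is O1, C6 (pentyl), C7 (O-lauroyl), C8 (ring CH2), C9 (bears the C10 carbinol). Target 24 ⇒ C10 ketone 23 (Felkin–Anh reduction) ⇒ acid 19 + nonenylzinc 22 (C10–C11) ⇒ hydroxy acid 16 ⇒ ketone 15 ⇒ exocyclic alkene 14.
2. Key disconnection: the ring bond C8–C9 of 14, made by Ireland–Claisen ring contraction of the seven-membered lactone 11, (5S)-6-methylidene-5-pentyl-1,4-dioxepan-2-one. The ester oxygen and the OCH2 carbon leave the ring as carboxyl and exocyclic methylidene.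
3. Enabling feature: C9 sits between ring oxygen O1 and C10, so C9/C10 can be carried as the α-carbon and carboxyl of an O1-alkylated glycolate. The ring CH2 (C8) is bonded to C7, which can be carried as an sp2 carbon (later C7=O, then the ester). C10(=O)–C9 / C8–C7(=CH2) is then an ester-enolate Claisen retron, and O1–C6 is the tether that turns it into a ring contraction.
4. 11 ⇐ hydroxy acid 9 ⇐ (S)-allylic alcohol 6 + bromoacetic acid; 6 ⇐ CBS reduction of enone 5 ⇐ 2-bromoallyl alcohol + hexanoic Weinreb amide. C6 is the only stereocentre set by a reagent; C9, C7 and C10 are relayed from it.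
5. Ring order: the temporary dioxepanone (step 6), then the oxolane, the only ring of the target (step 7).

Key step: step 7

Remark: compounds 3 and 20 are taken as catalogue chemicals.

## Route

Step 1
Reactants: 1 2-bromoprop-2-en-1-ol
Product: 2 1-{[(2-bromoprop-2-en-1-yl)oxy]methyl}-4-methoxybenzene
Conditions: NaH, 4-methoxybenzyl chloride, Bu4NI (cat.), THF, 0 °C to rt
Reagents that add atoms: 4-methoxybenzyl chloride, COc1ccc(CCl)cc1
Why: Williamson etherification of the primary alkoxide with the benzylic chloride should proceed cleanly, the vinyl bromide being inert to NaH at this temperature.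

Step 2
Reactants: 2 1-{[(2-bromoprop-2-en-1-yl)oxy]methyl}-4-methoxybenzene; 3 N-methoxy-N-methylhexanamide
Product: 5 2-{[(4-methoxyphenyl)methoxy]methyl}oct-1-en-3-one, via vinyllithium 4 (not isolated)
Conditions: t-BuLi (2 equiv), Et2O, −78 °C; then 3, −78 to −40 °C; poured into cold aq. HCl (1 M)
Reagents that add atoms: none
Why: Bromine–lithium exchange at −78 °C gives the 2-lithioallyl ether, which acylates the Weinreb amide through the chelated tetrahedral adduct (Weinreb ketone synthesis), and the acidic inverse quench keeps the released amine from adding to the enone.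

Step 3
Reactants: 5 2-{[(4-methoxyphenyl)methoxy]methyl}oct-1-en-3-one
Product: 6 (3S)-2-{[(4-methoxyphenyl)methoxy]methyl}oct-1-en-3-ol
Conditions: (R)-2-methyl-CBS-oxazaborolidine (15 mol%), catecholborane, toluene, −78 °C; then MeOH, aq. NaOH wash
Reagents that add atoms: none
Why: In this Corey–Bakshi–Shibata reduction the α-branched alkenyl group acts as the large and n-pentyl as the small substituent, so the (R)-catalyst should deliver hydride to the face that gives the (S)-alcohol (sets C6), while catecholborane at −78 °C should leave the alkene alone.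

Step 4
Reactants: 6 (3S)-2-{[(4-methoxyphenyl)methoxy]methyl}oct-1-en-3-ol; 7 bromoacetic acid
Product: 8 {[(3S)-2-{[(4-methoxyphenyl)methoxy]methyl}oct-1-en-3-yl]oxy}acetic acid
Conditions: NaH (3 equiv), THF, 0 °C to reflux; then aq. HCl to pH 2
Reagents that add atoms: none
Why: Williamson etherification of the secondary sodium alkoxide with sodium bromoacetate should install the glycolate unit without touching C6, and the benzylic ether on the primary oxygen cannot migrate to the alkoxide.

Step 5
Reactants: 8 {[(3S)-2-{[(4-methoxyphenyl)methoxy]methyl}oct-1-en-3-yl]oxy}acetic acid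
Product: 9 {[(3S)-2-(hydroxymethyl)oct-1-en-3-yl]oxy}acetic acid
Conditions: DDQ, CH2Cl2/H2O (18:1), 0 °C to rt
Reagents that add atoms: none
Why: Oxidative cleavage of the 4-methoxybenzyl ether by DDQ (benzylic hydride abstraction, then hydrolysis of the oxocarbenium ion) should free the primary allylic alcohol while alkene and acid are untouched.

Step 6
Reactants: 9 {[(3S)-2-(hydroxymethyl)oct-1-en-3-yl]oxy}acetic acid
Product: 11 (5S)-6-methylidene-5-pentyl-1,4-dioxepan-2-one, via mixed anhydride 10 (not isolated)
Conditions: 2,4,6-trichlorobenzoyl chloride, Et3N, THF, rt; then slow addition to DMAP, toluene, 80 °C (high dilution)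
Reagents that add atoms: none
Why: Yamaguchi lactonisation (mixed anhydride, then DMAP-mediated acyl transfer to the primary alcohol under high dilution) should close the seven-membered ring, whose ether oxygen and sp2 carbon reduce transannular strain.

Step 7
Reactants: 11 (5S)-6-methylidene-5-pentyl-1,4-dioxepan-2-one
Product: 14 (2R,5S)-4-methylidene-5-pentyloxolane-2-carboxylic acid, via silyl ketene acetal 12 (not isolated), via trimethylsilyl ester 13 (not isolated)
Conditions: LDA, TMSCl/Et3N (premixed, present during deprotonation), THF, −100 °C to rt; then toluene, 90 °C; then aq. HCl (1 M), THF, rt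
Reagents that add atoms: none
Why: Proposed new method: LDA deprotonates C9 of the lactone while TMSCl traps the enolate at once as the cyclic silyl ketene acetal 12 (geometry fixed by the ring), and on warming the array C9=C10(OSiMe3)–O–CH2–C7=C8H2 undergoes a suprafacial [3,3]-sigmatropic shift that forms the C8–C9 bond, breaks the allylic ester C–O bond and leaves silyl ester 13, hydrolysed to 14 on work-up; the closest known reaction type is the Ireland–Claisen ring contraction of alkenyl lactones (6-alkenyl-1,4-dioxan-2-ones to dihydropyran-2-carboxylic acids, unsaturated macrolactones to carbocycles), which has not been shown for a 6-methylidene-1,4-dioxepan-2-one. The oxolane closes by transannular C–C bond formation inside the seven-membered ring, through a bicyclo[3.2.1]octane-like transition state in which C9 and C7 are the bridgeheads, C8 the one-atom bridge, O1–C6 the two-atom bridge and C10–O–CH2 the three-atom bridge that is cut. The one new stereocentre, C9, is set by C6: pentyl should sit exo on the two-atom bridge, turned away from the three-atom bridge and not eclipsed with the C7–CH2O bond, and because C10 belongs to that three-atom bridge, pentyl and carboxyl end up on opposite faces of the new ring (2,5-trans, 2R). The step needs the ester-side [3,3] shift to win over the [2,3]-Wittig shift of the free α-allyloxy enolate, over the alternative Claisen shift through the C6–O1 ether bond and over intermolecular acylation; the internal TMSCl quench at −100 °C leaves no free enolate, and the silyloxy group on C10 accelerates only cleavage of the adjacent ester C–O bond.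

Step 8
Reactants: 14 (2R,5S)-4-methylidene-5-pentyloxolane-2-carboxylic acid
Product: 15 (2R,5S)-4-oxo-5-pentyloxolane-2-carboxylic acid
Conditions: O3, CH2Cl2/MeOH, −78 °C; then Me2S, −78 °C to rt
Reagents that add atoms: ozone, [O-][O+]=O
Why: Ozonolysis with reductive work-up should convert the only C=C bond present (the terminal alkene of the side chain is introduced later for this reason) into the C7 ketone under neutral conditions that do not epimerise C6.

Step 9
Reactants: 15 (2R,5S)-4-oxo-5-pentyloxolane-2-carboxylic acid
Product: 16 (2R,4S,5S)-4-hydroxy-5-pentyloxolane-2-carboxylic acid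
Conditions: LiBH(s-Bu)3 (L-Selectride, 2.3 equiv), THF, −78 °C; then aq. HCl (1 M)
Reagents that add atoms: none
Why: After the first equivalent has turned the acid into the inert lithium carboxylate, the bulky trialkylborohydride should attack the ring ketone anti to the adjacent C6 pentyl group, which outweighs the more remote C9 substituent, giving the 4,5-cis alcohol (sets C7 as S).

Step 10
Reactants: 16 (2R,4S,5S)-4-hydroxy-5-pentyloxolane-2-carboxylic acid; 17 dodecanoyl chloride
Product: 19 (2R,4S,5S)-4-(dodecanoyloxy)-5-pentyloxolane-2-carboxylic acid, via mixed anhydride 18 (not isolated)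
Conditions: 17 (2.5 equiv), pyridine, DMAP (cat.), CH2Cl2, 0 °C to rt; then THF/H2O, rt
Reagents that add atoms: none
Why: DMAP-catalysed O-acylation with excess acid chloride should esterify the secondary alcohol, and the mixed anhydride formed at the carboxyl group is hydrolysed by water/pyridine while the secondary ester stays.

Step 11
Reactants: 19 (2R,4S,5S)-4-(dodecanoyloxy)-5-pentyloxolane-2-carboxylic acid; 20 9-bromonon-1-ene
Product: 23 (2S,3S,5R)-5-(dec-9-enoyl)-2-pentyloxolan-3-yl dodecanoate, via acid chloride 21 (not isolated), via alkylzinc bromide 22 (not isolated)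
Conditions: 19, (COCl)2, DMF (cat.), CH2Cl2, 0 °C to rt, then evaporation; separately 20, Zn dust, LiCl, THF, 50 °C; then both, Pd(PPh3)4 (5 mol%), THF, 0 °C to rt
Reagents that add atoms: none
Why: Negishi-type acylation (acyl chloride plus alkylzinc halide under zerovalent palladium catalysis) should form the C10–C11 bond, since the organozinc reagent neither attacks the laurate ester nor is basic enough to epimerise C9.

Step 12
Reactants: 23 (2S,3S,5R)-5-(dec-9-enoyl)-2-pentyloxolan-3-yl dodecanoate
Product: 24 (2S,3S,5R)-5-[(1R)-1-hydroxydec-9-en-1-yl]-2-pentyloxolan-3-yl dodecanoate (target)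
Conditions: LiBH(s-Bu)3 (1.2 equiv), THF, −78 °C; then H2O
Reagents that add atoms: none
Why: Felkin–Anh-controlled reduction of the 2-acyloxolane (ring C9–O1 bond anti to the incoming bulky hydride, which passes the C9–H) should give the threo (10R) alcohol, and the ester is inert to this reagent at −78 °C.

## Compound list

1 | 2-bromoprop-2-en-1-ol | OCC(Br)=C | starting material
2 | 1-{[(2-bromoprop-2-en-1-yl)oxy]methyl}-4-methoxybenzene | C=C(Br)COCc1ccc(OC)cc1 | intermediate
3 | N-methoxy-N-methylhexanamide | CCCCCC(=O)N(C)OC | starting material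
4 | {3-[(4-methoxyphenyl)methoxy]prop-1-en-2-yl}lithium | [Li]C(=C)COCc1ccc(OC)cc1 | intermediate
5 | 2-{[(4-methoxyphenyl)methoxy]methyl}oct-1-en-3-one | C=C(COCc1ccc(OC)cc1)C(=O)CCCCC | intermediate
6 | (3S)-2-{[(4-methoxyphenyl)methoxy]methyl}oct-1-en-3-ol | C=C(COCc1ccc(OC)cc1)[C@@H](O)CCCCC | intermediate
7 | bromoacetic acid | OC(=O)CBr | starting material
8 | {[(3S)-2-{[(4-methoxyphenyl)methoxy]methyl}oct-1-en-3-yl]oxy}acetic acid | C=C(COCc1ccc(OC)cc1)[C@@H](OCC(=O)O)CCCCC | intermediate
9 | {[(3S)-2-(hydroxymethyl)oct-1-en-3-yl]oxy}acetic acid | C=C(CO)[C@@H](OCC(=O)O)CCCCC | intermediate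
10 | {[(3S)-2-(hydroxymethyl)oct-1-en-3-yl]oxy}acetic 2,4,6-trichlorobenzoic anhydride | C=C(CO)[C@@H](OCC(=O)OC(=O)c1c(Cl)cc(Cl)cc1Cl)CCCCC | intermediate
11 | (5S)-6-methylidene-5-pentyl-1,4-dioxepan-2-one | O=C1CO[C@@H](CCCCC)C(=C)CO1 | intermediate
12 | trimethyl{[(5S)-6-methylidene-5-pentyl-6,7-dihydro-5H-1,4-dioxepin-2-yl]oxy}silane | C[Si](C)(C)OC1=CO[C@@H](CCCCC)C(=C)CO1 | intermediate
13 | trimethylsilyl (2R,5S)-4-methylidene-5-pentyloxolane-2-carboxylate | C[Si](C)(C)OC(=O)[C@H]1CC(=C)[C@H](CCCCC)O1 | intermediate
14 | (2R,5S)-4-methylidene-5-pentyloxolane-2-carboxylic acid | OC(=O)[C@H]1CC(=C)[C@H](CCCCC)O1 | intermediate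
15 | (2R,5S)-4-oxo-5-pentyloxolane-2-carboxylic acid | OC(=O)[C@H]1CC(=O)[C@H](CCCCC)O1 | intermediate
16 | (2R,4S,5S)-4-hydroxy-5-pentyloxolane-2-carboxylic acid | OC(=O)[C@H]1C[C@H](O)[C@H](CCCCC)O1 | intermediate
17 | dodecanoyl chloride | CCCCCCCCCCCC(=O)Cl | starting material
18 | dodecanoic (2R,4S,5S)-4-(dodecanoyloxy)-5-pentyloxolane-2-carboxylic anhydride | CCCCCCCCCCCC(=O)OC(=O)[C@H]1C[C@H](OC(=O)CCCCCCCCCCC)[C@H](CCCCC)O1 | intermediate
19 | (2R,4S,5S)-4-(dodecanoyloxy)-5-pentyloxolane-2-carboxylic acid | OC(=O)[C@H]1C[C@H](OC(=O)CCCCCCCCCCC)[C@H](CCCCC)O1 | intermediate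
20 | 9-bromonon-1-ene | C=CCCCCCCCBr | starting material
21 | (2R,4S,5S)-4-(dodecanoyloxy)-5-pentyloxolane-2-carbonyl chloride | ClC(=O)[C@H]1C[C@H](OC(=O)CCCCCCCCCCC)[C@H](CCCCC)O1 | intermediate
22 | non-8-en-1-ylzinc bromide | C=CCCCCCCC[Zn]Br | intermediate
23 | (2S,3S,5R)-5-(dec-9-enoyl)-2-pentyloxolan-3-yl dodecanoate | C=CCCCCCCCC(=O)[C@H]1C[C@H](OC(=O)CCCCCCCCCCC)[C@H](CCCCC)O1 | intermediate
24 | (2S,3S,5R)-5-[(1R)-1-hydroxydec-9-en-1-yl]-2-pentyloxolan-3-yl dodecanoate | C=CCCCCCCC[C@@H](O)[C@H]1C[C@H](OC(=O)CCCCCCCCCCC)[C@H](CCCCC)O1 | target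

## Step count and risks

Total step count: 12. Longest linear sequence: 12 steps (1 to 24); compounds 3, 7, 17 and 20 enter directly.

**Step 7 (Proposed new method).** The bridged transition state may not be reached, or the exo and endo placements of pentyl may be poorly discriminated, so that C9 forms as a mixture. The fallback sets out from 6, returns at 14, and closes the oxolane through the C9–O1 bond by known chemistry.
- DDQ would cleave the benzylic ether of 6 to (3S)-2-methylideneoctane-1,3-diol F1.
- Selective phosphorylation of the primary allylic hydroxyl (ClP(O)(OEt)2, pyridine, 0 °C) would give diethyl (3S)-3-hydroxy-2-methylideneoctyl phosphate F2.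
- Copper-catalysed allylic substitution with vinylmagnesium bromide (CuI cat., THF, −30 °C) would give (5S)-4-methylidenedec-1-en-5-ol F3; both allylic termini are CH2, so SN2 and SN2′ attack converge.
- Mukaiyama aerobic oxidative cyclisation would give [(2R,5S)-4-methylidene-5-pentyloxolan-2-yl]methanol F4. Conditions: Co(modp)2, i.e. cobalt bis(1-morpholinocarbamoyl-4,4-dimethylpentane-1,3-dionate) (divalent cobalt), O2, t-BuOOH (cat.), i-PrOH, 55 °C. This reaction type is known to give 2,5-trans-oxolanylmethanols from 1-substituted pent-4-en-1-ols.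
- TEMPO/PhI(OAc)2 in MeCN/H2O would oxidise the primary alcohol to acid 14.

**Step 6.** Intermolecular esterification (oligomer formation) may outrun closure of the seven-membered ring. The fallback sets out from 9 and returns at 11. The ring would be closed at the alkyl C–O bond instead of the acyl C–O bond: Mitsunobu activation of the primary allylic alcohol (PPh3, DIAD, toluene, high dilution, 0 °C to rt) with the carboxylate as nucleophile. SN2 and SN2′ attack lead to the same lactone because both allylic termini are CH2. This fallback makes no new compound (F0).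

**Step 12.** Felkin–Anh control may be eroded by lithium chelation between the ring oxygen and the ketone, so that hydride attacks the other carbonyl face. The fallback sets out from 19 and returns at 24; it sets C10 by chelation-controlled carbon–carbon bond formation instead of by reduction.
- Thioesterification (EtSH, DCC, DMAP cat., CH2Cl2) would give S-ethyl (2R,4S,5S)-4-(dodecanoyloxy)-5-pentyloxolane-2-carbothioate F5.
- Fukuyama reduction (Et3SiH, Pd on carbon, acetone, rt) would give (2S,3S,5R)-5-formyl-2-pentyloxolan-3-yl dodecanoate F6.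
- Addition of non-8-en-1-ylmagnesium bromide F7 (from 20 and Mg in Et2O) to F6 precomplexed with MgBr2·OEt2 (CH2Cl2, −78 °C; aq. NH4Cl) should proceed through the five-membered chelate of ring oxygen and aldehyde. This gives the threo alcohol 24, with the ester untouched at this temperature.

Further compounds
F1 | step 7 | (3S)-2-methylideneoctane-1,3-diol | OCC(=C)[C@@H](O)CCCCC
F2 | step 7 | diethyl (3S)-3-hydroxy-2-methylideneoctyl phosphate | CCOP(=O)(OCC)OCC(=C)[C@@H](O)CCCCC
F3 | step 7 | (5S)-4-methylidenedec-1-en-5-ol | C=CCC(=C)[C@@H](O)CCCCC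
F4 | step 7 | [(2R,5S)-4-methylidene-5-pentyloxolan-2-yl]methanol | OC[C@H]1CC(=C)[C@H](CCCCC)O1
F0 | step 6 | none | none
F5 | step 12 | S-ethyl (2R,4S,5S)-4-(dodecanoyloxy)-5-pentyloxolane-2-carbothioate | CCSC(=O)[C@H]1C[C@H](OC(=O)CCCCCCCCCCC)[C@H](CCCCC)O1
F6 | step 12 | (2S,3S,5R)-5-formyl-2-pentyloxolan-3-yl dodecanoate | O=C[C@H]1C[C@H](OC(=O)CCCCCCCCCCC)[C@H](CCCCC)O1
F7 | step 12 | non-8-en-1-ylmagnesium bromide | C=CCCCCCCC[Mg]Br
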